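**Plan**
- Retrosynthesis (xenicane numbering): the first cut is C7–C8 together with C8–O of the oxirane. Then follow C14=C15 (Wittig), C4a–C5 (conjugate addition), the lactone ester bond and C4=C4a (esterification, ring-closing metathesis), and C11–C11a (allylic substitution).
- Enabling feature: C7 (quaternary, bearing O and CH3) and C8 (O-bearing CH) are adjacent members of both the oxirane and the nine-membered carbocycle. The C–C bond that a C8 sulfur ylide and a C7 methyl ketone form on epoxidation is therefore also the ring-closing bond. The two arms start from the neighbouring, trans-configured lactone carbons C4a and C11a, and C11 is sp2.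
- Forward order: the δ-lactone ring arises first (metathesis) and its three arms are then completed. The nine-membered ring and the oxirane arise together in the last step.
- Stereochemistry: C11a comes from (R)-but-3-en-2-ol by anti-SN2' chirality transfer. C4a is set by copper-mediated addition anti to the C11a substituent, and C4 by kinetic protonation anti to the new C4a chain. C7 and C8 are set in the ring closure under control of C4a/C11a. The E geometry at C14=C15 comes from a stabilised ylide.

Key step: step 16

Remark: xenicane numbering is C1 = OCH2, O2, C3 = lactone C=O, C4, C4a, C5, C6, C7 (CH3), C8, C9, C10, C11 (=C19H2), C11a, with side chain C12–C16. In the oxan-2-one names, ring C3/C4/C5 correspond to C4/C4a/C11a.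

**Step 1**
Reactants: 1 (R)-but-3-en-2-ol; 2 allyloxy(tert-butyl)dimethylsilane
Product: 3 (2R,3E)-5-[(tert-butyldimethylsilyl)oxy]pent-3-en-2-ol
Conditions: second-generation Hoveyda–Grubbs catalyst (2 mol %), 2 (3 equiv), CH2Cl2, 40 °C
Reagents that add atoms: none
Why: Olefin cross-metathesis of a fast-reacting allyl silyl ether with a slower secondary allylic alcohol should favour the E cross-product while ethene escapes, and the carbinol centre of 1 is not touched.

**Step 2**
Reactants: 3 (2R,3E)-5-[(tert-butyldimethylsilyl)oxy]pent-3-en-2-ol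
Product: 4 (2R,3E)-5-[(tert-butyldimethylsilyl)oxy]pent-3-en-2-yl pyridine-2-carboxylate
Conditions: picolinic acid, DCC, DMAP (cat.), CH2Cl2, 23 °C
Reagents that add atoms: picolinic acid, O=C(O)c1ccccn1
Why: Steglich esterification takes place at oxygen, so the C–O stereocentre is retained and a chelating leaving group is installed for the copper step.

**Step 3**
Reactants: 5 5-chloropent-1-yne
Product: 7 2-bromo-5-chloropent-1-ene, via bromoboration adduct 6 (not isolated)
Conditions: B-bromo-9-borabicyclo[3.3.1]nonane, CH2Cl2, 0 °C; then AcOH, 0 → 23 °C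
Reagents that add atoms: B-bromo-9-borabicyclo[3.3.1]nonane, BrB1C2CCCC1CCC2
Why: Syn-bromoboration of a terminal alkyne places bromine on the internal carbon, and protodeboronation with acetic acid gives the 2-bromo-1-alkene with the alkyl chloride untouched.

**Step 4**
Reactants: 4 (2R,3E)-5-[(tert-butyldimethylsilyl)oxy]pent-3-en-2-yl pyridine-2-carboxylate; 7 2-bromo-5-chloropent-1-ene
Product: 10 tert-butyl{[(2R,3E)-2-(5-chloropent-1-en-2-yl)pent-3-en-1-yl]oxy}dimethylsilane, via alkenylmagnesium bromide 8 (not isolated), via magnesium dialkenylcuprate 9 (not isolated)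
Conditions: 7 (2.2 equiv), Mg, THF, 30 °C; CuBr·SMe2 (1.1 equiv), −40 °C; then 4, −40 → 0 °C
Reagents that add atoms: magnesium, [Mg]; CuBr·SMe2, Br[Cu].CSC (both end up only in 8 and 9)
Why: In this anti-SN2' allylic substitution of a secondary allylic picolinate with an alkenylcopper reagent, magnesium chelated by the pyridine nitrogen and the ester carbonyl activates the leaving group and copper attacks the γ-carbon anti to the C–O bond in the rotamer whose carbinol hydrogen eclipses the alkene, so that the R carbinol centre is transferred to R-configured C11a with formation of an E-propenyl group.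

**Step 5**
Reactants: 10 tert-butyl{[(2R,3E)-2-(5-chloropent-1-en-2-yl)pent-3-en-1-yl]oxy}dimethylsilane
Product: 11 (2R,3E)-2-(5-chloropent-1-en-2-yl)pent-3-en-1-ol
Conditions: camphorsulfonic acid (10 mol %), MeOH, 0 → 23 °C
Reagents that add atoms: none
Why: Acid-catalysed methanolysis cleaves a primary silyl ether under conditions too mild to move the skipped diene or touch C11a.

**Step 6**
Reactants: 12 triethyl phosphonoacetate; 13 2-(2-bromoethyl)-1,3-dioxolane
Product: 14 ethyl 2-(diethoxyphosphoryl)-4-(1,3-dioxolan-2-yl)butanoate (racemic)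
Conditions: NaH, NaI (cat.), DMF, 0 → 60 °C
Reagents that add atoms: none
Why: SN2 alkylation of the stabilised phosphonoacetate anion with a primary bromide is routine, and the new centre is destroyed in the next step.

**Step 7**
Reactants: 14 ethyl 2-(diethoxyphosphoryl)-4-(1,3-dioxolan-2-yl)butanoate
Product: 15 ethyl 4-(1,3-dioxolan-2-yl)-2-methylidenebutanoate
Conditions: 37 % aq. HCHO, K2CO3, 23 → 40 °C
Reagents that add atoms: formaldehyde, C=O
Why: Horner–Wadsworth–Emmons methylenation of an α-alkyl phosphonoacetate with aqueous formaldehyde is the standard entry to α-substituted acrylates.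

**Step 8**
Reactants: 15 ethyl 4-(1,3-dioxolan-2-yl)-2-methylidenebutanoate
Product: 16 4-(1,3-dioxolan-2-yl)-2-methylidenebutanoic acid
Conditions: LiOH, THF–H2O, 23 °C; then 1 M HCl to pH 4, 0 °C
Reagents that add atoms: lithium hydroxide, [Li+].[OH-]
Why: Saponification of the ethyl ester proceeds without attack on the acetal, which also survives the cold, weakly acidic work-up.

**Step 9**
Reactants: 11 (2R,3E)-2-(5-chloropent-1-en-2-yl)pent-3-en-1-ol; 16 4-(1,3-dioxolan-2-yl)-2-methylidenebutanoic acid
Product: 17 (2R,3E)-2-(5-chloropent-1-en-2-yl)pent-3-en-1-yl 4-(1,3-dioxolan-2-yl)-2-methylidenebutanoate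
Conditions: DCC, DMAP (cat.), CH2Cl2, 0 → 23 °C
Reagents that add atoms: none
Why: Steglich esterification of a primary alcohol joins the two fragments under nearly neutral conditions that leave C11a alone.

**Step 10**
Reactants: 17 (2R,3E)-2-(5-chloropent-1-en-2-yl)pent-3-en-1-yl 4-(1,3-dioxolan-2-yl)-2-methylidenebutanoate
Product: 18 (5R)-5-(5-chloropent-1-en-2-yl)-3-[2-(1,3-dioxolan-2-yl)ethyl]-5,6-dihydro-2H-pyran-2-one
Conditions: second-generation Hoveyda–Grubbs catalyst (5 mol %), 1,4-benzoquinone (10 mol %), toluene (2 mM), 80 °C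
Reagents that add atoms: none
Why: In this ring-closing metathesis the catalyst engages the propenyl group and closes the six-membered ring onto the acrylate alkene with loss of propene, the C11=C19 alkene on the same carbon cannot cyclise, and benzoquinone suppresses hydride-induced alkene migration so that C11a is kept.

**Step 11**
Reactants: 18 (5R)-5-(5-chloropent-1-en-2-yl)-3-[2-(1,3-dioxolan-2-yl)ethyl]-5,6-dihydro-2H-pyran-2-one; 19 2-(2-bromoethyl)-2-methyl-1,3-dioxolane
Product: 22 (3S,4S,5R)-5-(5-chloropent-1-en-2-yl)-3-[2-(1,3-dioxolan-2-yl)ethyl]-4-[2-(2-methyl-1,3-dioxolan-2-yl)ethyl]oxan-2-one, via Grignard reagent 20 (not isolated), via silyl ketene acetal 21 (not isolated)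
Conditions: 19, Mg, THF, 25 °C; then 18, CuBr·SMe2 (20 mol %), TMSCl (3 equiv), THF, −78 → −40 °C; then 0.5 M aq. citric acid, THF, 0 °C
Reagents that add atoms: magnesium, [Mg] (in 20 only); chlorotrimethylsilane, C[Si](C)(C)Cl (in 21 only)
Why: In this TMSCl-accelerated, copper-catalysed conjugate addition of a Grignard reagent the nucleophile enters ring C4 anti to the neighbouring C5 alkenyl group (4,5-trans), and hydrolysis of the silyl ketene acetal should deliver the proton to C3 from the face away from the new, pseudo-axial C4 chain, which leaves the C3 and C4 chains cis.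

**Step 12**
Reactants: 22 (3S,4S,5R)-5-(5-chloropent-1-en-2-yl)-3-[2-(1,3-dioxolan-2-yl)ethyl]-4-[2-(2-methyl-1,3-dioxolan-2-yl)ethyl]oxan-2-one
Product: 23 3-[(3S,4S,5R)-5-(5-chloropent-1-en-2-yl)-2-oxo-4-(3-oxobutyl)oxan-3-yl]propanal
Conditions: 1 M aq. HCl, THF, 23 °C
Reagents that add atoms: water, O
Why: Acid-catalysed hydrolysis frees the ketone and the aldehyde in one operation, and dilute acid at room temperature should not enolise the lactone at C3.

**Step 13**
Reactants: 23 3-[(3S,4S,5R)-5-(5-chloropent-1-en-2-yl)-2-oxo-4-(3-oxobutyl)oxan-3-yl]propanal; 24 methyl 2-(triphenylphosphoranylidene)propanoate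
Product: 25 methyl (2E)-5-[(3S,4S,5R)-5-(5-chloropent-1-en-2-yl)-2-oxo-4-(3-oxobutyl)oxan-3-yl]-2-methylpent-2-enoate
Conditions: CH2Cl2, 23 °C
Reagents that add atoms: none
Why: The Wittig reaction of a stabilised, weakly basic ylide takes place at the aldehyde only, gives the E-trisubstituted enoate, and leaves the methyl ketone and C3 untouched.

**Step 14**
Reactants: 25 methyl (2E)-5-[(3S,4S,5R)-5-(5-chloropent-1-en-2-yl)-2-oxo-4-(3-oxobutyl)oxan-3-yl]-2-methylpent-2-enoate
Product: 26 methyl (2E)-5-[(3S,4S,5R)-5-(5-iodopent-1-en-2-yl)-2-oxo-4-(3-oxobutyl)oxan-3-yl]-2-methylpent-2-enoate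
Conditions: NaI (10 equiv), acetone, reflux
Reagents that add atoms: sodium iodide, [Na+].[I-]
Why: The Finkelstein exchange of a primary chloride is driven by precipitation of NaCl and runs under neutral conditions.

**Step 15**
Reactants: 26 methyl (2E)-5-[(3S,4S,5R)-5-(5-iodopent-1-en-2-yl)-2-oxo-4-(3-oxobutyl)oxan-3-yl]-2-methylpent-2-enoate
Product: 27 diphenyl{4-[(3S,4S,5R)-3-[(3E)-5-methoxy-4-methyl-5-oxopent-3-en-1-yl]-2-oxo-4-(3-oxobutyl)oxan-5-yl]pent-4-en-1-yl}sulfonium triflate
Conditions: Ph2S (5 equiv), AgOTf (1.1 equiv), CH2Cl2, 23 °C, dark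
Reagents that add atoms: diphenyl sulfide, c1ccc(cc1)Sc1ccccc1; silver triflate AgOTf, [Ag+].[O-]S(=O)(=O)C(F)(F)F
Why: Silver-assisted S-alkylation of diphenyl sulfide with a primary iodide is the standard route to alkyldiphenylsulfonium salts, the excess sulfide outruns participation by the C11=C19 alkene, and two aryl groups on sulfur leave C8 as the only site for ylide formation.

**Step 16**
Reactants: 27 diphenyl{4-[(3S,4S,5R)-3-[(3E)-5-methoxy-4-methyl-5-oxopent-3-en-1-yl]-2-oxo-4-(3-oxobutyl)oxan-5-yl]pent-4-en-1-yl}sulfonium triflate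
Product: 30 acalycixeniolide H, via sulfonium ylide 28 (not isolated), via betaine 29 (not isolated)
Conditions: KHMDS (1.0 equiv, added over 4 h), THF (1 mM), −78 °C, then → −20 °C
Reagents that add atoms: none
Why: Proposed new method: KHMDS removes the most acidic proton of 27, a C8–H next to the diphenylsulfonium group (several pKa units below the methyl ketone, the lactone C4–H and the enoate γ-H); the non-stabilised ylide 28 then adds through C8 to the C7 ketone in an irreversible 9-exo-trig closure to betaine 29, and after rotation about the new C7–C8 bond the alkoxide displaces Ph2S from C8 with inversion in a 3-exo-tet closure, so that carbocycle and oxirane arise in one operation. The closest known reaction type is the Johnson–Corey–Chaykovsky epoxidation of ketones with diphenylsulfonium alkylides, whose intramolecular form is known only for five- to seven-membered rings, so the nine-membered closure is the new element. It should be feasible because the two arms leave the adjacent lactone carbons C4a and C11a as a trans-diequatorial, hence gauche, pair that points them toward each other, because sp2 C11 removes transannular hydrogen contacts, and because such a high-energy ylide adds to a methyl ketone with a low barrier even at −78 °C, while a concentration near 1 mM and slow addition of base hold back intermolecular epoxidation. The relative configuration at C7/C8 is set in the addition step: in the cisoid transition state (S+ and O gauche, favoured in a weakly polar, lithium-free medium) the closing chain keeps C6 and C9 gauche and the C7 methyl group takes the slot anti to C9 rather than the slot between C9 and SPh2, and this betaine can collapse only to the trans (E-type) oxirane. The absolute sense is relayed from C4a and C11a: SPh2 and the carbonyl oxygen must both point to the outside of the forming ring, and of the two such folds the one that leads to the less strained crown of the trans-fused bicycle, with the C7 methyl group kept away from the lactone ring, should present the Re face of the ketone to C8 and give 7S,8S. Chemoselectivity for the ketone rests on its higher electrophilicity compared with the lactone and ester carbonyl groups and on the low Michael reactivity of the α-methyl-β-alkyl enoate (which would also need a ten-membered transition state), and the use of exactly one equivalent of base protects the epimerisable C4 centre.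

**Compound list**
1 | (R)-but-3-en-2-ol | C[C@@H](O)C=C | starting material
2 | allyloxy(tert-butyl)dimethylsilane | C=CCO[Si](C)(C)C(C)(C)C | starting material
3 | (2R,3E)-5-[(tert-butyldimethylsilyl)oxy]pent-3-en-2-ol | C[C@@H](O)/C=C/CO[Si](C)(C)C(C)(C)C | intermediate
4 | (2R,3E)-5-[(tert-butyldimethylsilyl)oxy]pent-3-en-2-yl pyridine-2-carboxylate | C[C@@H](OC(=O)c1ccccn1)/C=C/CO[Si](C)(C)C(C)(C)C | intermediate
5 | 5-chloropent-1-yne | C#CCCCCl | starting material
6 | bromoboration adduct, (Z)-9-(2-bromo-5-chloropent-1-en-1-yl)-9-borabicyclo[3.3.1]nonane | ClCCC/C(Br)=C/B1C2CCCC1CCC2 | intermediate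
7 | 2-bromo-5-chloropent-1-ene | C=C(Br)CCCCl | intermediate
8 | alkenylmagnesium bromide, (5-chloropent-1-en-2-yl)magnesium bromide | C=C([Mg]Br)CCCCl | intermediate
9 | magnesium dialkenylcuprate, bromomagnesium bis(5-chloropent-1-en-2-yl)cuprate | C=C(CCCCl)[Cu-]C(=C)CCCCl.[Mg+]Br | intermediate
10 | tert-butyl{[(2R,3E)-2-(5-chloropent-1-en-2-yl)pent-3-en-1-yl]oxy}dimethylsilane | C=C(CCCCl)[C@H](CO[Si](C)(C)C(C)(C)C)/C=C/C | intermediate
11 | (2R,3E)-2-(5-chloropent-1-en-2-yl)pent-3-en-1-ol | C=C(CCCCl)[C@H](CO)/C=C/C | intermediate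
12 | triethyl phosphonoacetate | CCOC(=O)CP(=O)(OCC)OCC | starting material
13 | 2-(2-bromoethyl)-1,3-dioxolane | BrCCC1OCCO1 | starting material
14 | ethyl 2-(diethoxyphosphoryl)-4-(1,3-dioxolan-2-yl)butanoate (racemic) | CCOC(=O)C(CCC1OCCO1)P(=O)(OCC)OCC | intermediate
15 | ethyl 4-(1,3-dioxolan-2-yl)-2-methylidenebutanoate | C=C(CCC1OCCO1)C(=O)OCC | intermediate
16 | 4-(1,3-dioxolan-2-yl)-2-methylidenebutanoic acid | C=C(CCC1OCCO1)C(=O)O | intermediate
17 | (2R,3E)-2-(5-chloropent-1-en-2-yl)pent-3-en-1-yl 4-(1,3-dioxolan-2-yl)-2-methylidenebutanoate | C=C(CCCCl)[C@H](COC(=O)C(=C)CCC1OCCO1)/C=C/C | intermediate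
18 | (5R)-5-(5-chloropent-1-en-2-yl)-3-[2-(1,3-dioxolan-2-yl)ethyl]-5,6-dihydro-2H-pyran-2-one | C=C(CCCCl)[C@@H]1COC(=O)C(CCC2OCCO2)=C1 | intermediate
19 | 2-(2-bromoethyl)-2-methyl-1,3-dioxolane | CC1(CCBr)OCCO1 | starting material
20 | Grignard reagent, [2-(2-methyl-1,3-dioxolan-2-yl)ethyl]magnesium bromide | CC1(CC[Mg]Br)OCCO1 | intermediate
21 | silyl ketene acetal of 22 (4,5-trans, C2(OSiMe3)=C3) | C=C(CCCCl)[C@@H]1COC(O[Si](C)(C)C)=C(CCC2OCCO2)[C@H]1CCC1(C)OCCO1 | intermediate
22 | (3S,4S,5R)-5-(5-chloropent-1-en-2-yl)-3-[2-(1,3-dioxolan-2-yl)ethyl]-4-[2-(2-methyl-1,3-dioxolan-2-yl)ethyl]oxan-2-one | C=C(CCCCl)[C@@H]1COC(=O)[C@@H](CCC2OCCO2)[C@H]1CCC1(C)OCCO1 | intermediate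
23 | 3-[(3S,4S,5R)-5-(5-chloropent-1-en-2-yl)-2-oxo-4-(3-oxobutyl)oxan-3-yl]propanal | C=C(CCCCl)[C@@H]1COC(=O)[C@@H](CCC=O)[C@H]1CCC(C)=O | intermediate
24 | methyl 2-(triphenylphosphoranylidene)propanoate | COC(=O)C(C)=P(c1ccccc1)(c1ccccc1)c1ccccc1 | starting material
25 | methyl (2E)-5-[(3S,4S,5R)-5-(5-chloropent-1-en-2-yl)-2-oxo-4-(3-oxobutyl)oxan-3-yl]-2-methylpent-2-enoate | C=C(CCCCl)[C@@H]1COC(=O)[C@@H](CC/C=C(\C)C(=O)OC)[C@H]1CCC(C)=O | intermediate
26 | methyl (2E)-5-[(3S,4S,5R)-5-(5-iodopent-1-en-2-yl)-2-oxo-4-(3-oxobutyl)oxan-3-yl]-2-methylpent-2-enoate | C=C(CCCI)[C@@H]1COC(=O)[C@@H](CC/C=C(\C)C(=O)OC)[C@H]1CCC(C)=O | intermediate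
27 | diphenyl{4-[(3S,4S,5R)-3-[(3E)-5-methoxy-4-methyl-5-oxopent-3-en-1-yl]-2-oxo-4-(3-oxobutyl)oxan-5-yl]pent-4-en-1-yl}sulfonium triflate | C=C(CCC[S+](c1ccccc1)c1ccccc1)[C@@H]1COC(=O)[C@@H](CC/C=C(\C)C(=O)OC)[C@H]1CCC(C)=O.[O-]S(=O)(=O)C(F)(F)F | intermediate
28 | sulfonium ylide (C8 carbanion of 27) | C=C(CC[CH-][S+](c1ccccc1)c1ccccc1)[C@@H]1COC(=O)[C@@H](CC/C=C(\C)C(=O)OC)[C@H]1CCC(C)=O | intermediate
29 | betaine, (7S,8R)-8-(diphenylsulfonio)-7-oxido nine-membered carbocycle | C=C1CC[C@@H]([S+](c2ccccc2)c2ccccc2)[C@@](C)([O-])CC[C@@H]2[C@H](CC/C=C(\C)C(=O)OC)C(=O)OC[C@@H]12 | intermediate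
30 | acalycixeniolide H (4S,4aS,7S,8S,11aR) | C=C1CC[C@@H]2O[C@@]2(C)CC[C@@H]2[C@H](CC/C=C(\C)C(=O)OC)C(=O)OC[C@@H]12 | target

**Step count**
Total step count: 16. Longest linear sequence: 12 (steps 1, 2, 4, 5, 9–16).

**Steps most likely to fail**

1. Step 16.
   - What may go wrong: intermolecular ylide–ketone addition (oligomerisation) may outrun the nine-membered closure. Base may induce E2 loss of diphenyl sulfide from 27. Control of oxirane geometry (cis versus trans) or of the ring face may be poor. C4 may enolise.
   - Fallback (reductive carbonyl coupling instead of ylide chemistry, all known reaction types): it sets out from 26 and comes back at 30. Kornblum-type oxidation of 26 with trimethylamine N-oxide in DMSO at 23 °C gives the keto aldehyde F1. Samarium diiodide in THF at high dilution (−78 → 0 °C) closes the same C7–C8 bond by intramolecular pinacol coupling. Trivalent samarium bridging both oxygens should place them on the same side and give the (7S,8R)-cis-diol F2.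
   - Selective mesylation of the secondary C8 hydroxyl (MsCl, Et3N, CH2Cl2, −20 °C) gives the C8 mesylate F3. One equivalent of KHMDS in THF (−78 → 0 °C) then lets the C7 alkoxide attack C8 with inversion, which turns the cis-diol array into the trans-oxirane of 30.

2. Step 11.
   - What may go wrong: addition to the α-substituted lactone may be slow, with competing γ-deprotonation at ring C5 and loss of that stereocentre through a dienolate. Facial selectivity in the protonation at ring C3 may be poor, or the centre may drift to the more stable 3,4-trans epimer.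
   - Fallback (radical hydrogen-atom transfer instead of ionic protonation): it sets out from 21, made from 18 as in step 11, and comes back at 22. Compound 21 is quenched at −78 °C with PhSeCl to give the α-phenylselanyl lactone F4, and either C3 epimer serves. (Me3Si)3SiH with Et3B/air in toluene (−78 → 0 °C) generates the planar lactone α-radical. This radical should take hydrogen from the bulky silane on the face away from the neighbouring C4 chain and give 22.

3. Step 4.
   - What may go wrong: attack may occur at the α-carbon instead of the γ-carbon. Incomplete anti selectivity, or reaction through the minor rotamer, would erode enantiopurity. The chloro-substituted alkenylmagnesium reagent may decompose.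
   - Fallback (sigmatropic chirality transfer instead of copper substitution): it sets out from 7 and comes back at 11. Sonogashira coupling of 7 with commercial (S)-but-3-yn-2-ol (Pd(PPh3)2Cl2, CuI, Et3N) gives the enynol F5. Semihydrogenation (H2, Pd/CaCO3 poisoned with Pb(OAc)2, quinoline) gives the (Z)-dienol F6. O-alkylation with KH and iodomethyl(tributyl)stannane gives the stannylmethyl ether F7.
   - Tin–lithium exchange (n-BuLi, THF, −78 °C) then triggers the Wittig–Still [2,3]-rearrangement. Allylic 1,3-strain in the Z-alkene fixes the reactive rotamer, so the new C–CH2OH bond forms on the face of the breaking C–O bond and gives 11 with R configuration and an E-propenyl group.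

**Further compounds**
F1 | step 16 | methyl (2E)-2-methyl-5-[(3S,4S,5R)-2-oxo-4-(3-oxobutyl)-5-(5-oxopent-1-en-2-yl)oxan-3-yl]pent-2-enoate | C=C(CCC=O)[C@@H]1COC(=O)[C@@H](CC/C=C(\C)C(=O)OC)[C@H]1CCC(C)=O
F2 | step 16 | (4S,4aS,7S,8R,11aR)-7,8-dihydroxy analogue of 30 (cis-diol in place of the oxirane) | C=C1CC[C@@H](O)[C@@](C)(O)CC[C@@H]2[C@H](CC/C=C(\C)C(=O)OC)C(=O)OC[C@@H]12
F3 | step 16 | C8 methanesulfonate of F2 | C=C1CC[C@@H](OS(C)(=O)=O)[C@@](C)(O)CC[C@@H]2[C@H](CC/C=C(\C)C(=O)OC)C(=O)OC[C@@H]12
F4 | step 11 | (4S,5R)-3-phenylselanyl derivative of 22 (C3 configuration not defined) | C=C(CCCCl)[C@@H]1COC(=O)C(CCC2OCCO2)([Se]c2ccccc2)[C@H]1CCC1(C)OCCO1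
F5 | step 4 | (2S)-8-chloro-5-methylideneoct-3-yn-2-ol | C[C@H](O)C#CC(=C)CCCCl
F6 | step 4 | (2S,3Z)-8-chloro-5-methylideneoct-3-en-2-ol | C[C@H](O)/C=C\C(=C)CCCCl
F7 | step 4 | tributyl({[(2S,3Z)-8-chloro-5-methylideneoct-3-en-2-yl]oxy}methyl)stannane | C[C@H](OC[Sn](CCCC)(CCCC)CCCC)/C=C\C(=C)CCCCl
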